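# Synthesis plan for 4'-hydroxy-3,5,8,3'-tetramethoxy-7-prenyloxyflavone (15)

## The problem

The target is a flavone in which every position of ring C is substituted (O1, C2-aryl, C3-OMe, C4=O) and ring A carries four oxygens in a 1,2,3,5 pattern (O1 at C8a, OMe at C8, prenyloxy at C7, OMe at C5). There is no stereocentre and the prenyl double bond carries two identical methyl groups, so the problem is one of regiochemistry and of chemoselectivity among five ether oxygens and one free phenol. Three things are hard: the C2=C3 bond is a tetrasubstituted enol ether that must be made with its methoxy group in place; O7 must be told apart from the two methoxy oxygens of the same ring; and 4'-OH must end up free beside 3'-OMe. The aryl prenyl ether ionises in acid, undergoes Claisen rearrangement on heating, is reduced under hydrogenolysis and is attacked by electrophilic oxidants, so it must go on late, and 4'-OH must then be released under basic, mild and non-reducing conditions. The feature that the plan uses lies in ring A: O1 and O7 are both ortho to C8(OMe), and C4a and C6 are both ortho to C5(OMe), so removing C4 and the prenyl group leaves 2,5-dimethoxybenzene-1,3-diol, which has a mirror plane through C8 and C5. In this diol the two hydroxyls are equivalent, the two ring CH are equivalent, and each CH has exactly one hydroxyl neighbour, because the other ortho position of each hydroxyl is blocked by the C8 methoxy. One annulation across a hydroxyl and its neighbouring CH can therefore give only one constitutional isomer, and the hydroxyl it leaves is O7, the only free OH of the product. The C3 methoxy can ride in on the α-carbon of a β-keto ester, so ring C can be closed at a carbon–carbon bond (C4–C4a) onto an arene that carries no acyl group beforehand.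

## Retrosynthesis

**15 ⇒ 14 ⇒ 13.** The last two operations break the O–S bond of a 4'-O-tosylate (14 → 15) and make the O7–CH2 bond of the prenyl ether (13 → 14). The prenyl group comes after all hot and acidic chemistry. The tosylate is chosen because it has no acidic hydrogen, resists enolates at low temperature and neutral heat, and is removed by hydroxide, to which the prenyl ether is inert. Flavone 13 has a single free hydroxyl (7-OH), so the prenylation needs no selectivity.

**13 ⇒ 4 + 9.** Ring C is cut at C4–C4a and at O1–C2, giving the symmetric diol 4 and the acyclic α-methoxy-β-keto ester 9, which already holds C2, C3(OMe), C4 and ring B. A cut at O1–C2 alone, or at C2–C3, would lead back to an o-hydroxyaryl ketone whose ring-A oxygens must first be differentiated. The chosen double cut needs no differentiation: the product has three rings and six differentiated oxygens, the precursors a C8 arene with a mirror plane and an open chain. The forward reaction must acylate carbon instead of oxygen, give chromone instead of coumarin, and stop after one annulation.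

**9 ⇒ 6 + 7 (through 8); 6 ⇒ 5.** The bond between the aroyl carbon and the methoxy-bearing carbon (C2–C3 of the flavone) is cut. Forward, this is a crossed Claisen acylation of the lithium enolate of methyl methoxyacetate 7 by acid chloride 8, made from acid 6, which is vanillic acid 5 tosylated at the phenol. The B-ring pattern (3'-OMe, 4'-O) is bought with vanillic acid.

**4 ⇒ 3 ⇒ 2 ⇒ 1.** The two C–OH bonds of 4 are traced to two C–Br bonds (3), and these to the double ortho-bromination of 4-methoxyphenol 1. The hydroxyl of 1 places both bromines and, after methylation, becomes the C8 methoxy; the para-methoxy of 1 becomes 5-OMe. The 1,2,3,5 pattern and its symmetry thus come from the directing effect of one OH in a cheap para-disubstituted benzene.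

## Roads not taken

**Alternative 1:** the most obvious route, chalcone oxidation (Algar–Flynn–Oyamada), with cuts at O1–C2 and C3–O.
- Forward: Claisen–Schmidt condensation of acetophenone A1 with 4-O-MOM-vanillin would give chalcone A2; alkaline H2O2 would give flavonol A3; then 3-O-methylation and removal of the MOM group.
- Weakness in mechanism: A2 has a 6'-methoxy group (the future 5-OMe). This class of 2'-hydroxychalcones is diverted in alkaline peroxide towards attack at the α-carbon, giving aurone A4 in place of A3.
- Weakness in step economy: A1 needs C-acetylation and selective O-prenylation of the same diol 4; the flavonol needs a separate methylation; the prenyl ether has to survive the acidic MOM removal. This is about two steps more than the chosen plan.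
- The acylation–rearrangement variant of the O1–C2 closure (Baker–Venkataraman) is more secure than the chalcone route and is kept as the fallback of the key step.

**Alternative 2:** three-component carbonylative annulation, with cuts at C4a–C4, C4–C3 and O1–C2.
- Forward: mono-iodination of 4 would give iodophenol A5 (one isomer by symmetry). Palladium-catalysed carbonylative Sonogashira coupling of A5, CO and alkyne A6 (PdCl2(PPh3)2, amine base) with cyclisation of the ynone would give flavone A7.
- Weakness: A7 lacks the C3 oxygen. The tetrasubstituted enol ether, the hardest part of ring C, would still need C3 metalation, borylation, oxidation and methylation with 7-OH protected, at least three further steps.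
- Ynone closure can also go 5-exo to an aurone, and A6 needs two steps from vanillin.
- The chosen annulation delivers the C3 methoxy in the same operation.

**Alternative 3:** late union of rings B and C, with the cut at C2–C1'.
- Forward: oxidative C2–H arylation of chromone A8 with a 4-oxygenated 3-methoxyphenylboronic acid (Pd(OAc)2, divalent palladium, with an oxidant), or C2 metalation and cross-coupling.
- Weakness in step economy: A8 must itself be built from 4 by C-acylation with a methoxyacetyl unit and a one-carbon ring closure, so ring C costs two steps and the key step then forms one bond.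
- Weakness in mechanism: aryl–palladium addition to a 3-alkoxychromone places palladium on C3 beside OMe, with the C2–H needed for β-hydride elimination anti to it. C2-metalated chromones also tend to open to ynone phenoxides.

Key step: step 6

Remark on the chemistry: the target is achiral, so no descriptor is needed on the main route; 1, 5, 7 and all reagents are assumed to be catalogue chemicals.

## Route

Step 1
Reactants: 1 4-methoxyphenol
Product: 2 2,6-dibromo-4-methoxyphenol
Conditions: Br2 (2.1 equiv), CH2Cl2, 0 °C to rt
Reagents that add atoms: bromine, BrBr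
Why: Electrophilic aromatic bromination; the hydroxyl is the stronger director and its para position is blocked by the methoxy group, so both bromines should enter ortho to OH.

Step 2
Reactants: 2 2,6-dibromo-4-methoxyphenol
Product: 3 1,3-dibromo-2,5-dimethoxybenzene
Conditions: MeI, K2CO3, DMF, rt to 40 °C
Reagents that add atoms: iodomethane, CI
Why: Williamson O-methylation of the acidic 2,6-dibromophenol; this oxygen becomes the C8 methoxy of the target.

Step 3
Reactants: 3 1,3-dibromo-2,5-dimethoxybenzene
Product: 4 2,5-dimethoxybenzene-1,3-diol
Conditions: Pd2(dba)3 (cat.), tBuXPhos (cat.), KOH (6 equiv), 1,4-dioxane/H2O, 100 °C, Ar; then aq. HCl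
Reagents that add atoms: potassium hydroxide, [K+].[OH-]
Why: Palladium-catalysed hydroxylation of aryl bromides (C–O cross-coupling of the Buchwald–Hartwig type): oxidative addition to zerovalent palladium, exchange of bromide for hydroxide and C–O reductive elimination promoted by the bulky biaryl phosphine. The two C–Br bonds are equivalent, and excess KOH in water should favour phenol over diaryl ether.

Step 4
Reactants: 5 vanillic acid (4-hydroxy-3-methoxybenzoic acid)
Product: 6 3-methoxy-4-(tosyloxy)benzoic acid
Conditions: TsCl (1.2 equiv), NaOH (aq), THF, 0 °C to rt; then aq. HCl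
Reagents that add atoms: 4-methylbenzenesulfonyl chloride, Cc1ccc(S(=O)(=O)Cl)cc1
Why: Schotten–Baumann O-sulfonylation of the phenoxide; any mixed anhydride formed at the carboxylate is hydrolysed back in the aqueous base, so only the phenol should stay capped.

Step 5
Reactants: 6 3-methoxy-4-(tosyloxy)benzoic acid; 7 methyl methoxyacetate
Product: 9 methyl 2-methoxy-3-[3-methoxy-4-(tosyloxy)phenyl]-3-oxopropanoate, via acid chloride 8 (not isolated)
Conditions: (COCl)2, DMF (cat.), CH2Cl2, 0 °C to rt, evaporate; then 7 (2.2 equiv), LiN(SiMe3)2 (2.2 equiv), THF, −78 °C, add 8; AcOH quench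
Reagents that add atoms: oxalyl chloride, O=C(Cl)C(=O)Cl (supplies the chlorine of 8; no reagent atom remains in 9)
Why: Acid chloride formation followed by crossed Claisen C-acylation of the lithium ester enolate; the second equivalent of enolate deprotonates the more acidic product 9 and so should prevent double acylation, and the tosylate has no acidic hydrogen and should be inert to the enolate at −78 °C.

Step 6
Reactants: 4 2,5-dimethoxybenzene-1,3-diol (1.5 equiv); 9 methyl 2-methoxy-3-[3-methoxy-4-(tosyloxy)phenyl]-3-oxopropanoate
Product: 13 7-hydroxy-3,5,8-trimethoxy-2-[3-methoxy-4-(tosyloxy)phenyl]-4H-chromen-4-one, via acylketene 10 (not isolated), via aryl ester 11 (not isolated), via diketone 12 (not isolated)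
Conditions: neat melt (or Ph2O), 240 °C, Ar sweep, MeOH and H2O distilled out
Reagents that add atoms: none
Why: Mentzer-type thermal chromone synthesis (phenol plus β-keto ester without catalyst), the reaction type by which phloroglucinol and aroylacetates give 5,7-dihydroxyflavones. At 240 °C 9 should lose methanol to give acylketene 10, which 4 captures at oxygen to give aryl ester 11; 11 re-forms 10 at this temperature, so O-acylation is reversible and the acyl group ends on carbon, by 1,3-shift within 11 (thermal Fries rearrangement) or by direct attack of 10 on the ring, giving diketone 12. Ring C thus closes first at the carbon–carbon bond C4–C4a (electrophilic aromatic substitution at the CH that is ortho to OH, ortho to OMe and para to the second OH, a phloroglucinol-like position), then at O1–C2 by 6-exo-trig addition of the neighbouring phenol to the aryl ketone and loss of water, which is irreversible because it forms the aromatic pyranone. No stereocentre is formed. Regiochemistry needs no control: the two CH and the two OH of 4 are equivalent through the mirror plane, the acylated carbon has only one OH neighbour for the closure, and the other OH, now para to the new carbonyl, remains as 7-OH. Chromone should be preferred to coumarin because without acid the aryl ketone of 9 is not activated for attack by the arene, while the ketene carbon is the strongest electrophile present. A second annulation at C6 and 7-OH is held back by the excess of 4 and by the lower nucleophilicity of the ring once it carries the C4 carbonyl. The tosylate and the methyl ethers have no pathway open under neutral, base-free conditions, and the heat-sensitive prenyl ether is not yet present.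

Step 7
Reactants: 13 7-hydroxy-3,5,8-trimethoxy-2-[3-methoxy-4-(tosyloxy)phenyl]-4H-chromen-4-one
Product: 14 3,5,8-trimethoxy-2-[3-methoxy-4-(tosyloxy)phenyl]-7-(3-methylbut-2-enyloxy)-4H-chromen-4-one
Conditions: prenyl bromide (1.2 equiv), K2CO3, acetone, 50 °C
Reagents that add atoms: prenyl bromide (1-bromo-3-methylbut-2-ene), CC(C)=CCBr
Why: Williamson ether synthesis (SN2 at the primary allylic bromide) on the only free hydroxyl; 7-OH is a vinylogous carboxylic acid and is ionised by K2CO3, and 50 °C is far below the onset of Claisen rearrangement of an aryl prenyl ether.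

Step 8
Reactants: 14 3,5,8-trimethoxy-2-[3-methoxy-4-(tosyloxy)phenyl]-7-(3-methylbut-2-enyloxy)-4H-chromen-4-one
Product: 15 2-(4-hydroxy-3-methoxyphenyl)-3,5,8-trimethoxy-7-(3-methylbut-2-enyloxy)-4H-chromen-4-one (the target)
Conditions: KOH (aq, 5 equiv), THF/H2O, 60 °C; then AcOH to pH 6
Reagents that add atoms: none
Why: Alkaline hydrolysis of an aryl sulfonate by attack of hydroxide at sulfur; the leaving phenoxide is conjugated through C2=C3 with the C4 carbonyl, which should speed the cleavage, and water instead of an alcohol as solvent avoids an alkyl tosylate that could alkylate the freed phenoxide. The prenyl ether and the methyl ethers are inert to base, and the work-up with acetic acid is too mild to ionise the prenyl ether.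

## Compound list

1 | 4-methoxyphenol | COc1ccc(O)cc1 | starting material
2 | 2,6-dibromo-4-methoxyphenol | COc1cc(Br)c(O)c(Br)c1 | intermediate
3 | 1,3-dibromo-2,5-dimethoxybenzene | COc1cc(Br)c(OC)c(Br)c1 | intermediate
4 | 2,5-dimethoxybenzene-1,3-diol | COc1cc(O)c(OC)c(O)c1 | intermediate
5 | vanillic acid (4-hydroxy-3-methoxybenzoic acid) | COc1cc(C(=O)O)ccc1O | starting material
6 | 3-methoxy-4-(tosyloxy)benzoic acid | COc1cc(C(=O)O)ccc1OS(=O)(=O)c1ccc(C)cc1 | intermediate
7 | methyl methoxyacetate | COCC(=O)OC | starting material
8 | 3-methoxy-4-(tosyloxy)benzoyl chloride | COc1cc(C(=O)Cl)ccc1OS(=O)(=O)c1ccc(C)cc1 | intermediate (not isolated)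
9 | methyl 2-methoxy-3-[3-methoxy-4-(tosyloxy)phenyl]-3-oxopropanoate | COC(=O)C(OC)C(=O)c1ccc(OS(=O)(=O)c2ccc(C)cc2)c(OC)c1 | intermediate
10 | 2-methoxy-3-[3-methoxy-4-(tosyloxy)phenyl]-3-oxoprop-1-en-1-one (acylketene) | COC(=C=O)C(=O)c1ccc(OS(=O)(=O)c2ccc(C)cc2)c(OC)c1 | intermediate (not isolated)
11 | 3-hydroxy-2,5-dimethoxyphenyl 2-methoxy-3-[3-methoxy-4-(tosyloxy)phenyl]-3-oxopropanoate | COc1cc(O)c(OC)c(OC(=O)C(OC)C(=O)c2ccc(OS(=O)(=O)c3ccc(C)cc3)c(OC)c2)c1 | intermediate (not isolated)
12 | 1-(2,4-dihydroxy-3,6-dimethoxyphenyl)-2-methoxy-3-[3-methoxy-4-(tosyloxy)phenyl]propane-1,3-dione | COc1cc(O)c(OC)c(O)c1C(=O)C(OC)C(=O)c1ccc(OS(=O)(=O)c2ccc(C)cc2)c(OC)c1 | intermediate (not isolated)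
13 | 7-hydroxy-3,5,8-trimethoxy-2-[3-methoxy-4-(tosyloxy)phenyl]-4H-chromen-4-one | COc1cc(-c2oc3c(OC)c(O)cc(OC)c3c(=O)c2OC)ccc1OS(=O)(=O)c1ccc(C)cc1 | intermediate
14 | 3,5,8-trimethoxy-2-[3-methoxy-4-(tosyloxy)phenyl]-7-(3-methylbut-2-enyloxy)-4H-chromen-4-one | COc1cc(-c2oc3c(OC)c(OCC=C(C)C)cc(OC)c3c(=O)c2OC)ccc1OS(=O)(=O)c1ccc(C)cc1 | intermediate
15 | 2-(4-hydroxy-3-methoxyphenyl)-3,5,8-trimethoxy-7-(3-methylbut-2-enyloxy)-4H-chromen-4-one | COc1cc(-c2oc3c(OC)c(OCC=C(C)C)cc(OC)c3c(=O)c2OC)ccc1O | target

## Step count and risks

Total step count: 8. Longest linear sequence: 6 steps (steps 1, 2, 3, 6, 7, 8; the branch through steps 4 and 5 joins at step 6).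

**Step 6 (key step).**
- Most likely to go wrong: attack of the arene on the ketone carbonyl instead of the ketene carbon (the Pechmann mode, giving a coumarin skeleton); hydrolysis of the ketene by the water set free, followed by decarboxylation; and a second annulation on the product. All are favoured by the long residence at 240 °C that a sluggish C-acylation would require.
- Fallback (sets out from 4, returns at 13):
  - Houben–Hoesch acylation of 4 with methoxyacetonitrile (ZnCl2, HCl, Et2O, 0 °C; then hot water) should give 1-(2,4-dihydroxy-3,6-dimethoxyphenyl)-2-methoxyethan-1-one F1 as the only isomer, again by symmetry.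
  - Both hydroxyls are acylated with acid chloride 8 (pyridine, CH2Cl2) to give 4-(methoxyacetyl)-2,5-dimethoxy-1,3-phenylene bis[3-methoxy-4-(tosyloxy)benzoate] F2.
  - Baker–Venkataraman rearrangement (LiN(SiMe3)2, THF, −78 to 0 °C) moves the ortho aroyl group to carbon and gives the 4-O-aroyl 1,3-diketone F3.
  - Cyclodehydration (AcOH, catalytic H2SO4, 60 °C) gives the 7-O-aroyl flavone F4.
  - Methanolysis of the aryl carboxylate (K2CO3, MeOH, 0 °C to rt), which is much faster than cleavage of the aryl sulfonate, returns to 13.

**Step 3.**
- Most likely to go wrong: stalling after the first hydroxylation (the bromophenoxide is a poorer partner for oxidative addition), diaryl ether formation by the intermediate phenoxide, hydrodebromination, and air oxidation of the electron-rich product in hot base.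
- Fallback (sets out from 3, returns at 4): double Miyaura borylation (PdCl2(dppf), bis(pinacolato)diboron, KOAc, dioxane, 90 °C) should give 2,2'-(2,5-dimethoxy-1,3-phenylene)bis(4,4,5,5-tetramethyl-1,3,2-dioxaborolane) F5, and oxidation of both C–B bonds (H2O2, NaOH, THF/H2O, 0 °C) returns to 4.

**Step 5.**
- Most likely to go wrong: O-acylation of the enolate, self-condensation of 7, and sulfonyl transfer from the tosylate to excess enolate.
- Fallback (sets out from 8, returns at 9):
  - Decarboxylative acylation of KO2CCH2CO2Me (MgCl2, Et3N, MeCN) should give methyl 3-[3-methoxy-4-(tosyloxy)phenyl]-3-oxopropanoate F6.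
  - Diazo transfer (4-acetamidobenzenesulfonyl azide, Et3N, MeCN) gives methyl 2-diazo-3-[3-methoxy-4-(tosyloxy)phenyl]-3-oxopropanoate F7.
  - O–H insertion of the rhodium carbene into methanol (Rh2(OAc)4, MeOH, CH2Cl2, rt) returns to 9.

**Step 8.**
- Most likely to go wrong: addition of hydroxide at C2 of the neutral pyranone, with ring opening and retro-Claisen cleavage, competing with attack at sulfur.
- Fallback (sets out from 13, returns at 15):
  - The tosylate is hydrolysed before prenylation (KOH, THF/H2O, 60 °C), where the 7-phenoxide makes the pyranone electron-rich and should shield C2, giving 7-hydroxy-2-(4-hydroxy-3-methoxyphenyl)-3,5,8-trimethoxy-4H-chromen-4-one F8.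
  - Mono-prenylation then relies on acidity instead of a protecting group: 7-OH, para to the C4 carbonyl, is expected to be more acidic than the guaiacol-type 4'-OH, so prenyl bromide (1.0 equiv) with KHCO3 in DMF at rt should alkylate O7 and give 15.

## Further compounds

F1 | step 6 | 1-(2,4-dihydroxy-3,6-dimethoxyphenyl)-2-methoxyethan-1-one | COCC(=O)c1c(O)c(OC)c(O)cc1OC
F2 | step 6 | 4-(methoxyacetyl)-2,5-dimethoxy-1,3-phenylene bis[3-methoxy-4-(tosyloxy)benzoate] | COCC(=O)c1c(OC(=O)c2ccc(OS(=O)(=O)c3ccc(C)cc3)c(OC)c2)c(OC)c(OC(=O)c2ccc(OS(=O)(=O)c3ccc(C)cc3)c(OC)c2)cc1OC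
F3 | step 6 | 3-hydroxy-2,5-dimethoxy-4-{2-methoxy-3-[3-methoxy-4-(tosyloxy)phenyl]-3-oxopropanoyl}phenyl 3-methoxy-4-(tosyloxy)benzoate | COc1cc(OC(=O)c2ccc(OS(=O)(=O)c3ccc(C)cc3)c(OC)c2)c(OC)c(O)c1C(=O)C(OC)C(=O)c1ccc(OS(=O)(=O)c2ccc(C)cc2)c(OC)c1
F4 | step 6 | 3,5,8-trimethoxy-2-[3-methoxy-4-(tosyloxy)phenyl]-4-oxo-4H-chromen-7-yl 3-methoxy-4-(tosyloxy)benzoate | COc1cc(-c2oc3c(OC)c(OC(=O)c4ccc(OS(=O)(=O)c5ccc(C)cc5)c(OC)c4)cc(OC)c3c(=O)c2OC)ccc1OS(=O)(=O)c1ccc(C)cc1
F5 | step 3 | 2,2'-(2,5-dimethoxy-1,3-phenylene)bis(4,4,5,5-tetramethyl-1,3,2-dioxaborolane) | COc1cc(B2OC(C)(C)C(C)(C)O2)c(OC)c(B2OC(C)(C)C(C)(C)O2)c1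
F6 | step 5 | methyl 3-[3-methoxy-4-(tosyloxy)phenyl]-3-oxopropanoate | COC(=O)CC(=O)c1ccc(OS(=O)(=O)c2ccc(C)cc2)c(OC)c1
F7 | step 5 | methyl 2-diazo-3-[3-methoxy-4-(tosyloxy)phenyl]-3-oxopropanoate | COC(=O)C(=[N+]=[N-])C(=O)c1ccc(OS(=O)(=O)c2ccc(C)cc2)c(OC)c1
F8 | step 8 | 7-hydroxy-2-(4-hydroxy-3-methoxyphenyl)-3,5,8-trimethoxy-4H-chromen-4-one | COc1cc(-c2oc3c(OC)c(O)cc(OC)c3c(=O)c2OC)ccc1O
A1 | alternative 1 | 1-[2-hydroxy-3,6-dimethoxy-4-(3-methylbut-2-enyloxy)phenyl]ethan-1-one | CC(=O)c1c(O)c(OC)c(OCC=C(C)C)cc1OC
A2 | alternative 1 | (E)-1-[2-hydroxy-3,6-dimethoxy-4-(3-methylbut-2-enyloxy)phenyl]-3-[3-methoxy-4-(methoxymethoxy)phenyl]prop-2-en-1-one | COCOc1ccc(/C=C/C(=O)c2c(O)c(OC)c(OCC=C(C)C)cc2OC)cc1OC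
A3 | alternative 1 | 3-hydroxy-5,8-dimethoxy-2-[3-methoxy-4-(methoxymethoxy)phenyl]-7-(3-methylbut-2-enyloxy)-4H-chromen-4-one | COCOc1ccc(-c2oc3c(OC)c(OCC=C(C)C)cc(OC)c3c(=O)c2O)cc1OC
A4 | alternative 1 | (Z)-4,7-dimethoxy-2-[3-methoxy-4-(methoxymethoxy)benzylidene]-6-(3-methylbut-2-enyloxy)benzofuran-3(2H)-one | COCOc1ccc(/C=C2\Oc3c(OC)c(OCC=C(C)C)cc(OC)c3C2=O)cc1OC
A5 | alternative 2 | 4-iodo-2,5-dimethoxybenzene-1,3-diol | COc1cc(O)c(OC)c(O)c1I
A6 | alternative 2 | 4-ethynyl-2-methoxyphenyl 4-methylbenzenesulfonate | C#Cc1ccc(OS(=O)(=O)c2ccc(C)cc2)c(OC)c1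
A7 | alternative 2 | 7-hydroxy-5,8-dimethoxy-2-[3-methoxy-4-(tosyloxy)phenyl]-4H-chromen-4-one | COc1cc(-c2cc(=O)c3c(OC)cc(O)c(OC)c3o2)ccc1OS(=O)(=O)c1ccc(C)cc1
A8 | alternative 3 | 7-hydroxy-3,5,8-trimethoxy-4H-chromen-4-one | COc1coc2c(OC)c(O)cc(OC)c2c1=O
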